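**Plan**
1. Retrosynthesis cuts, in this order: the three aryl O–methyl bonds; the Cα–Cβ bond of the propanoate chain (made as an alkene by a Wittig reaction); the furan O1–C2 bond (ring contraction of a 3-bromocoumarin); the pyranone C3=C4 and acyl–O bonds (ketene-ylide annulation of an ortho-hydroxybenzophenone); the aryl–C(=O) bond of that benzophenone (aryllithium plus Weinreb amide).
2. Enabling feature: the furan ring O1–C2–C3–C3a–C7a, with an aryl group on C3 and a carbon substituent on C2, is the contracted pyranone ring of a 4-aryl-3-bromocoumarin. Coumarin C3, C4, C5-methyl and C7-oxygen become benzofuran C2, C3, C4-methyl and C6-oxygen, and the lactone carbonyl carbon becomes the first chain carbon on C2.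
3. Forward order: ring B Weinreb amide is ortho-methylated; the ring A aryllithium is acylated; BCl3 frees the chelated phenol; the pyranone ring is closed; C3 is brominated; the pyranone is contracted to the furan; the carboxyl group is reduced and extended by two carbons; the alkene is hydrogenated; the methyl ethers are cleaved last.
4. Stereochemistry: the target has no stereocentre; the (E)-alkene from the Wittig step is removed by hydrogenation.

Key step: step 9

Remark: the target SMILES carries no stereodescriptor, so the hindered aryl–benzofuran axis is taken as not fixed and is left uncontrolled.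

**Step 1**
Reactants: 1 3,5-dimethoxy-4-methylbenzoic acid
Product: 3 N,3,5-trimethoxy-N,4-dimethylbenzamide, via acyl imidazolide 2 (not isolated)
Conditions: CDI, CH2Cl2, rt; then MeNH(OMe)·HCl, rt
Reagents that add atoms: N,O-dimethylhydroxylamine hydrochloride, CNOC.Cl; 1,1'-carbonyldiimidazole, O=C(n1ccnc1)n1ccnc1 (its imidazole stays only in 2)
Why: Weinreb amide synthesis by acyl transfer, in which CDI turns the unhindered acid into the acyl imidazolide and N,O-dimethylhydroxylamine then attacks the carbonyl with loss of imidazole.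

**Step 2**
Reactants: 3 N,3,5-trimethoxy-N,4-dimethylbenzamide
Product: 4 2-bromo-N,3,5-trimethoxy-N,4-dimethylbenzamide
Conditions: NBS (1.0 equiv), MeCN, 0 °C to rt
Reagents that add atoms: N-bromosuccinimide, O=C1CCC(=O)N1Br
Why: Electrophilic aromatic bromination at C2 (equivalent to C6), which is ortho to one methoxy group and para to the other and is the only kind of open position, while the first bromine and the stoichiometry should hold the reaction at the monobromide.

**Step 3**
Reactants: 4 2-bromo-N,3,5-trimethoxy-N,4-dimethylbenzamide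
Product: 5 N,3,5-trimethoxy-N,2,4-trimethylbenzamide
Conditions: trimethylboroxine, Pd(OAc)2 (cat.), SPhos, K3PO4, toluene/H2O, 100 °C
Reagents that add atoms: trimethylboroxine, CB1OB(C)OB(C)O1
Why: Suzuki–Miyaura cross-coupling with a methylboron reagent (oxidative addition of the aryl bromide to zerovalent palladium, methyl transfer from boron, reductive elimination), with the bulky SPhos ligand serving the di-ortho-substituted bromide and the Weinreb amide left untouched.

**Step 4**
Reactants: 6 3,5-dimethoxytoluene
Product: 7 2-bromo-3,5-dimethoxytoluene (2-bromo-1,5-dimethoxy-3-methylbenzene)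
Conditions: NBS (1.0 equiv), MeCN, 0 °C
Reagents that add atoms: N-bromosuccinimide, O=C1CCC(=O)N1Br
Why: Electrophilic aromatic bromination of an orcinol diether, where the carbon ortho to methyl (para to one methoxy, ortho to the other) is the known preferred site over the crowded carbon between the two methoxy groups.

**Step 5**
Reactants: 7 2-bromo-3,5-dimethoxytoluene; 5 N,3,5-trimethoxy-N,2,4-trimethylbenzamide
Product: 10 (2,4-dimethoxy-6-methylphenyl)(3,5-dimethoxy-2,4-dimethylphenyl)methanone, via aryllithium 8 (not isolated), via lithium hemiaminal chelate 9 (not isolated)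
Conditions: 7, n-BuLi, THF, −78 °C; then 5, −78 °C to 0 °C; 1 M HCl
Reagents that add atoms: n-butyllithium, [Li]CCCC (its lithium is carried only by 8 and 9)
Why: Bromine–lithium exchange followed by Weinreb ketone synthesis, in which the aryllithium adds only once because the lithium-chelated tetrahedral adduct 9 persists until the acidic quench releases the diaryl ketone.

**Step 6**
Reactants: 10 (2,4-dimethoxy-6-methylphenyl)(3,5-dimethoxy-2,4-dimethylphenyl)methanone
Product: 12 (2-hydroxy-4-methoxy-6-methylphenyl)(3,5-dimethoxy-2,4-dimethylphenyl)methanone, via dichloroboron chelate 11 (not isolated)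
Conditions: BCl3 (1.2 equiv), CH2Cl2, −78 °C to 0 °C; H2O
Reagents that add atoms: boron trichloride, ClB(Cl)Cl (boron and chlorine stay only in 11)
Why: Chelation-controlled ether cleavage, in which BCl3 binds the ketone oxygen and the single ortho methoxy group in a six-membered chelate and chloride removes that methyl group, whereas the meta and para methoxy groups cannot chelate and should stay.

**Step 7**
Reactants: 12 (2-hydroxy-4-methoxy-6-methylphenyl)(3,5-dimethoxy-2,4-dimethylphenyl)methanone; 13 (triphenylphosphoranylidene)ketene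
Product: 15 4-(3,5-dimethoxy-2,4-dimethylphenyl)-7-methoxy-5-methyl-2H-chromen-2-one, via acyl ylide ester 14 (not isolated)
Conditions: toluene, 110 °C
Reagents that add atoms: none
Why: Coumarin synthesis with the Bestmann ylide, in which the phenol adds to the ketene carbon to give acyl ylide ester 14 and its intramolecular Wittig reaction with the neighbouring ketone forms C3=C4 and closes the six-membered pyranone ring.

**Step 8**
Reactants: 15 4-(3,5-dimethoxy-2,4-dimethylphenyl)-7-methoxy-5-methyl-2H-chromen-2-one
Product: 16 3-bromo-4-(3,5-dimethoxy-2,4-dimethylphenyl)-7-methoxy-5-methyl-2H-chromen-2-one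
Conditions: NBS (1.05 equiv), MeCN, 0 °C to rt, dark
Reagents that add atoms: N-bromosuccinimide, O=C1CCC(=O)N1Br
Why: Electrophilic bromination at C3 of a 7-alkoxycoumarin (attack on the styrene-like C3=C4 bond activated through C4a by the para 7-methoxy group, then loss of the C3 proton), a standard reaction of 4-substituted 7-methoxycoumarins, while the only free carbon of ring B is screened by the biaryl axis and conjugated with just one methoxy group because the other is twisted out of plane by its two flanking methyl groups.

**Step 9**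
Reactants: 16 3-bromo-4-(3,5-dimethoxy-2,4-dimethylphenyl)-7-methoxy-5-methyl-2H-chromen-2-one
Product: 19 3-(3,5-dimethoxy-2,4-dimethylphenyl)-6-methoxy-4-methyl-1-benzofuran-2-carboxylic acid, via ring-opened dianion 17 (not isolated), via sodium carboxylate 18 (not isolated)
Conditions: NaOH (4 equiv), EtOH/H2O, reflux; then 2 M HCl to pH 1
Reagents that add atoms: sodium hydroxide, [Na+].[OH-]
Why: Hydroxide opens the lactone of 16 to dianion 17, a 2-bromo-3,3-diarylacrylate whose ring A phenoxide sits on the alkene carbon next to the one carrying bromine. The phenoxide oxygen adds to the bromine-bearing carbon, the charge is taken up at the doubly benzylic carbon, and loss of bromide restores the double bond as furan C2=C3 (nucleophilic vinylic substitution by addition–elimination), giving carboxylate 18 and, after acidification, acid 19. This is the Perkin rearrangement (coumarin-to-benzofuran ring contraction) of 3-halocoumarins, which is established for 4-alkyl and 4-aryl substrates. The furan ring O1–C2–C3–C3a–C7a closes by forming O1–C2 in a formally 5-endo-trig attack on the sp2 carbon, the usual mode of this rearrangement, driven by the full charge on oxygen and by heat. No stereocentre is created, so no control element is needed, and the alkene geometry of 17 is irrelevant because the nucleophile attacks the alkene carbon itself. The step needs a single oxygen nucleophile and bromine on C3 only: every other phenol is a methyl ether that is inert to hot alkali, and any acrylate that fails to cyclise should relactonise to 16 on acidification and can be resubmitted.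

**Step 10**
Reactants: 19 3-(3,5-dimethoxy-2,4-dimethylphenyl)-6-methoxy-4-methyl-1-benzofuran-2-carboxylic acid
Product: 21 [3-(3,5-dimethoxy-2,4-dimethylphenyl)-6-methoxy-4-methyl-1-benzofuran-2-yl]methanol, via aluminium alkoxide 20 (not isolated)
Conditions: LiAlH4, THF, 0 °C to rt; aqueous work-up
Reagents that add atoms: lithium aluminium hydride, [Li+].[AlH4-] (the metals stay only in 20)
Why: Hydride reduction of a carboxylic acid to the primary alcohol with LiAlH4, to which the aryl methyl ethers and the benzofuran are inert.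

**Step 11**
Reactants: 21 [3-(3,5-dimethoxy-2,4-dimethylphenyl)-6-methoxy-4-methyl-1-benzofuran-2-yl]methanol; 22 methyl (triphenylphosphoranylidene)acetate
Product: 24 methyl (2E)-3-[3-(3,5-dimethoxy-2,4-dimethylphenyl)-6-methoxy-4-methyl-1-benzofuran-2-yl]prop-2-enoate, via aldehyde 23 (not isolated)
Conditions: MnO2 (10 equiv), 22 (1.3 equiv), CH2Cl2, rt to 40 °C
Reagents that add atoms: none
Why: Tandem oxidation–Wittig reaction, in which MnO2 oxidises the benzylic-type furylmethanol to aldehyde 23 and the stabilised ylide traps it as it forms to give the (E)-acrylate.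

**Step 12**
Reactants: 24 methyl (2E)-3-[3-(3,5-dimethoxy-2,4-dimethylphenyl)-6-methoxy-4-methyl-1-benzofuran-2-yl]prop-2-enoate
Product: 25 methyl 3-[3-(3,5-dimethoxy-2,4-dimethylphenyl)-6-methoxy-4-methyl-1-benzofuran-2-yl]propanoate
Conditions: H2 (1 atm), Pd/C (10%), EtOAc, rt
Reagents that add atoms: none
Why: Heterogeneous catalytic hydrogenation of the disubstituted conjugated alkene, under which the tetrasubstituted aromatic C2=C3 bond of the benzofuran and the aryl ethers should not be reduced.

**Step 13**
Reactants: 25 methyl 3-[3-(3,5-dimethoxy-2,4-dimethylphenyl)-6-methoxy-4-methyl-1-benzofuran-2-yl]propanoate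
Product: 27 talarominine A (methyl 3-[3-(3,5-dihydroxy-2,4-dimethylphenyl)-6-hydroxy-4-methyl-1-benzofuran-2-yl]propanoate), via aryl dibromoborate 26 (not isolated)
Conditions: BBr3 (6 equiv), CH2Cl2, −78 °C to 0 °C; then MeOH, 0 °C to 40 °C
Reagents that add atoms: boron tribromide, BrB(Br)Br (boron and bromine stay only in 26)
Why: Lewis acid cleavage of aryl methyl ethers with BBr3 (oxygen–boron complexation, bromide attack on methyl), with the aliphatic methyl ester reacting far more slowly at or below 0 °C, while the methanol quench destroys the aryl borates and its HBr would return any acid formed to the methyl ester by Fischer esterification.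

**Compound list**
1 | 3,5-dimethoxy-4-methylbenzoic acid | COc1cc(C(=O)O)cc(OC)c1C | starting material
2 | (1H-imidazol-1-yl)(3,5-dimethoxy-4-methylphenyl)methanone, acyl imidazolide formed in the flask | COc1cc(C(=O)n2ccnc2)cc(OC)c1C | intermediate
3 | N,3,5-trimethoxy-N,4-dimethylbenzamide | COc1cc(C(=O)N(C)OC)cc(OC)c1C | intermediate
4 | 2-bromo-N,3,5-trimethoxy-N,4-dimethylbenzamide | COc1cc(C(=O)N(C)OC)c(Br)c(OC)c1C | intermediate
5 | N,3,5-trimethoxy-N,2,4-trimethylbenzamide | COc1cc(C(=O)N(C)OC)c(C)c(OC)c1C | intermediate
6 | 3,5-dimethoxytoluene | COc1cc(C)cc(OC)c1 | starting material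
7 | 2-bromo-3,5-dimethoxytoluene (2-bromo-1,5-dimethoxy-3-methylbenzene) | COc1cc(C)c(Br)c(OC)c1 | intermediate
8 | (2,4-dimethoxy-6-methylphenyl)lithium, formed in the flask | [Li]c1c(C)cc(OC)cc1OC | intermediate
9 | lithium (2,4-dimethoxy-6-methylphenyl)(3,5-dimethoxy-2,4-dimethylphenyl)[methoxy(methyl)amino]methanolate, chelated tetrahedral adduct formed in the flask | [Li]OC(N(C)OC)(c1c(C)cc(OC)cc1OC)c1cc(OC)c(C)c(OC)c1C | intermediate
10 | (2,4-dimethoxy-6-methylphenyl)(3,5-dimethoxy-2,4-dimethylphenyl)methanone | COc1cc(C)c(C(=O)c2cc(OC)c(C)c(OC)c2C)c(OC)c1 | intermediate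
11 | dichloro[2-(3,5-dimethoxy-2,4-dimethylbenzoyl)-5-methoxy-3-methylphenoxy]borane, boron chelated by the ketone oxygen, formed in the flask | COc1cc(C)c(C(=O)c2cc(OC)c(C)c(OC)c2C)c(OB(Cl)Cl)c1 | intermediate
12 | (2-hydroxy-4-methoxy-6-methylphenyl)(3,5-dimethoxy-2,4-dimethylphenyl)methanone | COc1cc(C)c(C(=O)c2cc(OC)c(C)c(OC)c2C)c(O)c1 | intermediate
13 | (triphenylphosphoranylidene)ketene | O=C=C=P(c1ccccc1)(c1ccccc1)c1ccccc1 | starting material
14 | 2-(3,5-dimethoxy-2,4-dimethylbenzoyl)-5-methoxy-3-methylphenyl (triphenylphosphoranylidene)acetate, formed in the flask | O=C(C=P(c1ccccc1)(c1ccccc1)c1ccccc1)Oc1cc(OC)cc(C)c1C(=O)c1cc(OC)c(C)c(OC)c1C | intermediate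
15 | 4-(3,5-dimethoxy-2,4-dimethylphenyl)-7-methoxy-5-methyl-2H-chromen-2-one | O=C1Oc2cc(OC)cc(C)c2C(c2cc(OC)c(C)c(OC)c2C)=C1 | intermediate
16 | 3-bromo-4-(3,5-dimethoxy-2,4-dimethylphenyl)-7-methoxy-5-methyl-2H-chromen-2-one | O=C1Oc2cc(OC)cc(C)c2C(c2cc(OC)c(C)c(OC)c2C)=C1Br | intermediate
17 | disodium (2E)-2-bromo-3-(3,5-dimethoxy-2,4-dimethylphenyl)-3-(4-methoxy-2-methyl-6-oxidophenyl)prop-2-enoate, formed in the flask | [Na+].[Na+].[O-]C(=O)/C(Br)=C(\c1c(C)cc(OC)cc1[O-])c1cc(OC)c(C)c(OC)c1C | intermediate
18 | sodium 3-(3,5-dimethoxy-2,4-dimethylphenyl)-6-methoxy-4-methyl-1-benzofuran-2-carboxylate, formed in the flask | [Na+].[O-]C(=O)c1oc2cc(OC)cc(C)c2c1-c1cc(OC)c(C)c(OC)c1C | intermediate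
19 | 3-(3,5-dimethoxy-2,4-dimethylphenyl)-6-methoxy-4-methyl-1-benzofuran-2-carboxylic acid | OC(=O)c1oc2cc(OC)cc(C)c2c1-c1cc(OC)c(C)c(OC)c1C | intermediate
20 | lithium {[3-(3,5-dimethoxy-2,4-dimethylphenyl)-6-methoxy-4-methyl-1-benzofuran-2-yl]methoxy}trihydridoaluminate, the aluminium alkoxide drawn in its simplest form, formed in the flask | [Li+].[AlH3-]OCc1oc2cc(OC)cc(C)c2c1-c1cc(OC)c(C)c(OC)c1C | intermediate
21 | [3-(3,5-dimethoxy-2,4-dimethylphenyl)-6-methoxy-4-methyl-1-benzofuran-2-yl]methanol | OCc1oc2cc(OC)cc(C)c2c1-c1cc(OC)c(C)c(OC)c1C | intermediate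
22 | methyl (triphenylphosphoranylidene)acetate | COC(=O)C=P(c1ccccc1)(c1ccccc1)c1ccccc1 | starting material
23 | 3-(3,5-dimethoxy-2,4-dimethylphenyl)-6-methoxy-4-methyl-1-benzofuran-2-carbaldehyde, formed in the flask | O=Cc1oc2cc(OC)cc(C)c2c1-c1cc(OC)c(C)c(OC)c1C | intermediate
24 | methyl (2E)-3-[3-(3,5-dimethoxy-2,4-dimethylphenyl)-6-methoxy-4-methyl-1-benzofuran-2-yl]prop-2-enoate | COC(=O)/C=C/c1oc2cc(OC)cc(C)c2c1-c1cc(OC)c(C)c(OC)c1C | intermediate
25 | methyl 3-[3-(3,5-dimethoxy-2,4-dimethylphenyl)-6-methoxy-4-methyl-1-benzofuran-2-yl]propanoate | COC(=O)CCc1oc2cc(OC)cc(C)c2c1-c1cc(OC)c(C)c(OC)c1C | intermediate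
26 | methyl 3-{3-[3,5-bis(dibromoboryloxy)-2,4-dimethylphenyl]-6-(dibromoboryloxy)-4-methyl-1-benzofuran-2-yl}propanoate, the aryl borate drawn in its simplest form, formed in the flask | COC(=O)CCc1oc2cc(OB(Br)Br)cc(C)c2c1-c1cc(OB(Br)Br)c(C)c(OB(Br)Br)c1C | intermediate
27 | talarominine A, methyl 3-[3-(3,5-dihydroxy-2,4-dimethylphenyl)-6-hydroxy-4-methyl-1-benzofuran-2-yl]propanoate | COC(=O)CCc1oc2cc(O)cc(C)c2c1-c1cc(O)c(C)c(O)c1C | target

**Step count and risks**
Total: 13 steps. Longest linear sequence: 12 steps (steps 1, 2, 3 and 5 to 13, from acid 1); step 4 is a one-step side branch.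

Steps most likely to fail:

1. Step 8. Site selectivity may be lost: the electrophile could attack the one free carbon of ring B, or C6/C8 of ring A, beside or instead of C3, giving mixtures and over-bromination. Fallback, from 15 back to 16: the position is fixed by C–H acidity instead of nucleophilicity. 15 is deprotonated at C3, the sp2 C–H next to the lactone carbonyl, with the TMP-zinc amide base TMPZnCl·LiCl (THF, 25 to 50 °C). This should give chlorido[4-(3,5-dimethoxy-2,4-dimethylphenyl)-7-methoxy-5-methyl-2-oxo-2H-chromen-3-yl]zinc F1. F1 is quenched with Br2 (1.0 equiv, −78 °C), which reacts with the carbon–zinc bond far faster than with the arenes, to deliver 16.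

2. Step 7. The intramolecular olefination may stall at the crowded ketone, which carries three ortho substituents, so that the ylide ester decomposes or hydrolyses before ring closure. Fallback, from 12 back to 15: the phenol of 12 is esterified with diethylphosphonoacetic acid (EDC, DMAP cat., CH2Cl2) to give 2-(3,5-dimethoxy-2,4-dimethylbenzoyl)-5-methoxy-3-methylphenyl (diethoxyphosphoryl)acetate F2. Its more nucleophilic phosphonate anion (NaH, THF, 0 °C to reflux) should close the pyranone by intramolecular Horner–Wadsworth–Emmons olefination to give 15.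

3. Step 5. The hindered, basic aryllithium may deprotonate the ortho methyl group of the amide or cleave its N–O bond by elimination instead of adding to the carbonyl. Fallback, from 5 and 7 back to 10: 5 is reduced with i-Bu2AlH (THF, −78 °C) to 3,5-dimethoxy-2,4-dimethylbenzaldehyde F3. Aryllithium 8 (from 7, n-BuLi, THF, −78 °C) adds to this far more reactive carbonyl to give racemic (2,4-dimethoxy-6-methylphenyl)(3,5-dimethoxy-2,4-dimethylphenyl)methanol F4. Its stereocentre disappears on oxidation with MnO2 (CH2Cl2, rt) to ketone 10.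

**Further compounds**
F1 | step 8 | chlorido[4-(3,5-dimethoxy-2,4-dimethylphenyl)-7-methoxy-5-methyl-2-oxo-2H-chromen-3-yl]zinc | O=C1Oc2cc(OC)cc(C)c2C(c2cc(OC)c(C)c(OC)c2C)=C1[Zn]Cl
F2 | step 7 | 2-(3,5-dimethoxy-2,4-dimethylbenzoyl)-5-methoxy-3-methylphenyl (diethoxyphosphoryl)acetate | CCOP(=O)(CC(=O)Oc1cc(OC)cc(C)c1C(=O)c1cc(OC)c(C)c(OC)c1C)OCC
F3 | step 5 | 3,5-dimethoxy-2,4-dimethylbenzaldehyde | COc1cc(C=O)c(C)c(OC)c1C
F4 | step 5 | (2,4-dimethoxy-6-methylphenyl)(3,5-dimethoxy-2,4-dimethylphenyl)methanol (racemic) | COc1cc(C)c(C(O)c2cc(OC)c(C)c(OC)c2C)c(OC)c1
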